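**Retrosynthetic overview**

1. Target 27 ⇐ C8 methacrylation of 26 ⇐ epoxy diol 25, where a lipase acetylates only the primary C14-OH, so both esters go on after the oxirane without further protecting groups.
2. Oxirane (C1/C10) ⇐ Sharpless epoxidation with D-(−)-diethyl tartrate of macrocyclic allylic alcohol 23; ten-membered ring ⇐ ring-closing metathesis at C1=C10 of seco-diene 21.
3. C7–C8 bond with the C7 and C8 stereocentres ⇐ Zn Barbier coupling of bromomethyl butenolide 14 with β,γ-unsaturated aldehyde 19, which also unveils the α-methylene lactone.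
4. 14 ⇐ carbonylative lactonization of a Z-iodoallylic alcohol ⇐ catalytic asymmetric alkynylation of enal 6 (C6, first stereocentre); 19 ⇐ 2-methylidenepropane-1,3-diol.
5. Ring order: γ-lactone (ring A) first, ten-membered carbocycle (ring B) second, oxirane (ring C) last.

Assumption: germacranolide numbering is used for positions (C6 lactone carbinol, C8 ester carbinol, C1/C10 oxirane carbons, C14 the CH2OAc carbon), and (S,S)-ProPhenol is taken as the ligand enantiomer that gives (R)-9; if Mosher ester analysis shows the opposite sense, the (R,R)-ligand is used.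

**Route**

Step 1
Reactants: 1 but-3-enylmagnesium bromide; 2 ethyl but-2-ynoate
Product: 4 ethyl (2E)-3-methylhepta-2,6-dienoate, via but-3-enylcopper 3 (not isolated)
Conditions: CuBr·SMe2 (1.0 equiv), THF, −78 °C; then 2, −78 °C; aq. NH4Cl at −78 °C
Reagents that add atoms: none
Why: syn-carbocupration (conjugate addition) of the organocopper reagent to the ynoate at low temperature puts the butenyl group cis to the new vinylic H, so the E-enoate forms stereospecifically.

Step 2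
Reactants: 4 ethyl (2E)-3-methylhepta-2,6-dienoate
Product: 5 (2E)-3-methylhepta-2,6-dien-1-ol
Conditions: iBu2AlH (2.2 equiv), CH2Cl2, −78 °C; aqueous work-up
Reagents that add atoms: none
Why: 1,2-reduction of the conjugated ester by iBu2AlH gives the allylic alcohol and leaves both alkenes alone.

Step 3
Reactants: 5 (2E)-3-methylhepta-2,6-dien-1-ol
Product: 6 (2E)-3-methylhepta-2,6-dienal
Conditions: MnO2 (15 equiv), CH2Cl2, rt
Reagents that add atoms: none
Why: chemoselective MnO2 oxidation of the allylic alcohol stops at the enal without touching the terminal alkene or the E geometry.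

Step 4
Reactants: 6 (2E)-3-methylhepta-2,6-dienal; 7 tert-butyldimethyl(prop-2-yn-1-yloxy)silane
Product: 9 (4R,5E)-1-{[tert-butyl(dimethyl)silyl]oxy}-6-methyldeca-5,9-dien-2-yn-4-ol, via alkynyl(methyl)zinc 8 (not isolated)
Conditions: Me2Zn (3 equiv), (S,S)-ProPhenol (20 mol %), Ph3P=O (40 mol %), toluene, 4 °C
Reagents that add atoms: none
Why: catalytic asymmetric alkynylation (Trost ProPhenol method), in which the chiral complex formed from Me2Zn and ProPhenol delivers the alkynyl group to one face of the enal in a 1,2-addition and sets C6 (R), the first stereocentre.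

Step 5
Reactants: 9 (4R,5E)-1-{[tert-butyl(dimethyl)silyl]oxy}-6-methyldeca-5,9-dien-2-yn-4-ol
Product: 11 (2Z,4R,5E)-1-{[tert-butyl(dimethyl)silyl]oxy}-2-iodo-6-methyldeca-2,5,9-trien-4-ol, via cyclic alkenylalanate 10 (not isolated)
Conditions: NaAlH2(OCH2CH2OCH3)2, THF, 0 °C; then I2, THF, −78 °C
Reagents that add atoms: iodine, II
Why: hydroxyl-directed trans-hydroalumination of the propargylic alcohol places Al on the distal alkyne carbon, and iodination of the C–Al bond with retention gives the Z-iodide with I cis to the carbinol.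

Step 6
Reactants: 11 (2Z,4R,5E)-1-{[tert-butyl(dimethyl)silyl]oxy}-2-iodo-6-methyldeca-2,5,9-trien-4-ol
Product: 12 (5R)-3-({[tert-butyl(dimethyl)silyl]oxy}methyl)-5-[(1E)-2-methylhexa-1,5-dien-1-yl]furan-2(5H)-one
Conditions: CO (1 atm), PdCl2(PPh3)2 (5 mol %), K2CO3, THF, rt
Reagents that add atoms: carbon monoxide, [C-]#[O+]
Why: PdCl2(PPh3)2-catalysed carbonylative lactonization (oxidative addition into C–I, CO insertion, capture by the cis hydroxyl) closes the butenolide (ring A) without breaking any bond at C6.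

Step 7
Reactants: 12 (5R)-3-({[tert-butyl(dimethyl)silyl]oxy}methyl)-5-[(1E)-2-methylhexa-1,5-dien-1-yl]furan-2(5H)-one
Product: 13 (5R)-3-(hydroxymethyl)-5-[(1E)-2-methylhexa-1,5-dien-1-yl]furan-2(5H)-one
Conditions: HF·pyridine, pyridine, THF, 0 °C to rt
Reagents that add atoms: none
Why: fluoride-mediated cleavage of the primary silyl ether under buffered conditions that neither open the butenolide nor epimerise C6.

Step 8
Reactants: 13 (5R)-3-(hydroxymethyl)-5-[(1E)-2-methylhexa-1,5-dien-1-yl]furan-2(5H)-one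
Product: 14 (5R)-3-(bromomethyl)-5-[(1E)-2-methylhexa-1,5-dien-1-yl]furan-2(5H)-one
Conditions: CBr4, PPh3, CH2Cl2, 0 °C
Reagents that add atoms: tetrabromomethane, BrC(Br)(Br)Br
Why: Appel bromination converts the primary allylic alcohol into the bromide by SN2 at CH2 under neutral conditions.

Step 9
Reactants: 15 2-methylidenepropane-1,3-diol
Product: 16 2-{[(4-methoxybenzyl)oxy]methyl}prop-2-en-1-ol
Conditions: 15 (3 equiv), NaH (1 equiv), 4-methoxybenzyl chloride (1 equiv), Bu4NI (cat.), THF/DMF, 0 °C to rt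
Reagents that add atoms: 4-methoxybenzyl chloride, COc1ccc(CCl)cc1
Why: Williamson monoetherification of the symmetric diol, with the diol in excess to suppress the bis-ether.

Step 10
Reactants: 16 2-{[(4-methoxybenzyl)oxy]methyl}prop-2-en-1-ol
Product: 17 1-({[2-(bromomethyl)prop-2-en-1-yl]oxy}methyl)-4-methoxybenzene
Conditions: CBr4, PPh3, CH2Cl2, 0 °C
Reagents that add atoms: tetrabromomethane, BrC(Br)(Br)Br
Why: Appel bromination of the remaining primary allylic alcohol, with the benzyl-type ether inert.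

Step 11
Reactants: 17 1-({[2-(bromomethyl)prop-2-en-1-yl]oxy}methyl)-4-methoxybenzene
Product: 18 3-{[(4-methoxybenzyl)oxy]methyl}but-3-en-1-ol
Conditions: Zn dust, 37% aq. HCHO, THF/sat. aq. NH4Cl, rt
Reagents that add atoms: formaldehyde, C=O
Why: Zn-mediated aqueous Barbier allylation of formaldehyde adds the C8 carbon, and the symmetric 2-substituted allyl unit makes the regiochemistry irrelevant.

Step 12
Reactants: 18 3-{[(4-methoxybenzyl)oxy]methyl}but-3-en-1-ol
Product: 19 3-{[(4-methoxybenzyl)oxy]methyl}but-3-enal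
Conditions: Dess–Martin periodinane, pyridine, CH2Cl2, 0 °C; used at once
Reagents that add atoms: none
Why: Dess–Martin oxidation under buffered, non-basic conditions gives the β,γ-unsaturated aldehyde without migration of the double bond into conjugation.

Step 13
Reactants: 14 (5R)-3-(bromomethyl)-5-[(1E)-2-methylhexa-1,5-dien-1-yl]furan-2(5H)-one; 19 3-{[(4-methoxybenzyl)oxy]methyl}but-3-enal
Product: 20 (4R,5R)-4-[(1S)-1-hydroxy-3-{[(4-methoxybenzyl)oxy]methyl}but-3-en-1-yl]-3-methylidene-5-[(1E)-2-methylhexa-1,5-dien-1-yl]oxolan-2-one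
Conditions: Zn dust, THF/sat. aq. NH4Cl (2:1), 0 °C to rt
Reagents that add atoms: none
Why: Zn-mediated Barbier allylation in which the butenolide allyl unit adds through its ring γ-carbon (C7) on the face anti to the C6 side chain, via a chair Zimmerman–Traxler transition state with the aldehyde residue equatorial, giving the trans lactone, the anti C7/C8 relationship (8S) and the α-methylene lactone.

Step 14
Reactants: 20 (4R,5R)-4-[(1S)-1-hydroxy-3-{[(4-methoxybenzyl)oxy]methyl}but-3-en-1-yl]-3-methylidene-5-[(1E)-2-methylhexa-1,5-dien-1-yl]oxolan-2-one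
Product: 21 (4S,5R)-4-[(1S)-3-{[(4-methoxybenzyl)oxy]methyl}-1-[(triethylsilyl)oxy]but-3-en-1-yl]-3-methylidene-5-[(1E)-2-methylhexa-1,5-dien-1-yl]oxolan-2-one
Conditions: Et3SiOTf, 2,6-lutidine, CH2Cl2, −78 °C
Reagents that add atoms: triethylsilyl trifluoromethanesulfonate, CC[Si](CC)(CC)OS(=O)(=O)C(F)(F)F
Why: silyl ether formation at the hindered C8 hydroxyl with the reactive triflate and a non-nucleophilic base; the descriptor at C7 changes only because of the new Si substituent.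

Step 15
Reactants: 21 (4S,5R)-4-[(1S)-3-{[(4-methoxybenzyl)oxy]methyl}-1-[(triethylsilyl)oxy]but-3-en-1-yl]-3-methylidene-5-[(1E)-2-methylhexa-1,5-dien-1-yl]oxolan-2-one
Product: 22 (6R,7S,8S)-14-[(4-methoxybenzyl)oxy]-8-[(triethylsilyl)oxy]germacra-1(10),4,11(13)-trien-12,6-olide (4E; C1=C10 with C2 and C9 cis on the ring, E by CIP)
Conditions: second-generation Hoveyda–Grubbs catalyst (15 mol %), 1,4-benzoquinone (30 mol %), toluene (1 mM), 90 °C
Reagents that add atoms: none
Why: ring-closing metathesis between the terminal vinyl group and the 1,1-disubstituted alkene with loss of ethene closes ring B as the less strained ring-cis trisubstituted alkene, while the electron-poor α-methylene lactone and the trisubstituted C4=C5 alkene do not compete.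

Step 16
Reactants: 22 (6R,7S,8S)-14-[(4-methoxybenzyl)oxy]-8-[(triethylsilyl)oxy]germacra-1(10),4,11(13)-trien-12,6-olide
Product: 23 (6R,7S,8S)-14-hydroxy-8-[(triethylsilyl)oxy]germacra-1(10),4,11(13)-trien-12,6-olide
Conditions: DDQ (1.2 equiv), CH2Cl2/pH 7 buffer (10:1), 0 °C
Reagents that add atoms: none
Why: oxidative cleavage of the 4-methoxybenzyl ether by DDQ frees the allylic C14 hydroxyl and leaves the silyl ether and the alkenes intact.

Step 17
Reactants: 23 (6R,7S,8S)-14-hydroxy-8-[(triethylsilyl)oxy]germacra-1(10),4,11(13)-trien-12,6-olide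
Product: 24 (1R,6R,7S,8S,10R)-1,10-epoxy-14-hydroxy-8-[(triethylsilyl)oxy]germacra-4,11(13)-dien-12,6-olide
Conditions: Ti(OiPr)4 (0.3 equiv), D-(−)-diethyl tartrate (0.36 equiv), t-BuOOH, 4 Å molecular sieves, CH2Cl2, −20 °C
Reagents that add atoms: tert-butyl hydroperoxide, CC(C)(C)OO
Why: Sharpless asymmetric epoxidation, in which the Ti(OiPr)4/D-(−)-diethyl tartrate complex binds the C14 hydroxyl and delivers oxygen to the face that gives the (1R,10R)-oxirane (reagent control), the cis ring fusion following from the alkene geometry and the other alkenes, not being allylic alcohols, staying untouched.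

Step 18
Reactants: 24 (1R,6R,7S,8S,10R)-1,10-epoxy-14-hydroxy-8-[(triethylsilyl)oxy]germacra-4,11(13)-dien-12,6-olide
Product: 25 (1R,6R,7R,8S,10R)-1,10-epoxy-8,14-dihydroxygermacra-4,11(13)-dien-12,6-olide
Conditions: HF·pyridine, pyridine, THF, 0 °C
Reagents that add atoms: none
Why: buffered fluoride desilylation removes the triethylsilyl group at 0 °C without opening the trisubstituted oxirane.

Step 19
Reactants: 25 (1R,6R,7R,8S,10R)-1,10-epoxy-8,14-dihydroxygermacra-4,11(13)-dien-12,6-olide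
Product: 26 (1R,6R,7R,8S,10R)-14-acetoxy-1,10-epoxy-8-hydroxygermacra-4,11(13)-dien-12,6-olide
Conditions: lipase (Candida antarctica lipase B, immobilised), vinyl acetate, t-BuOMe, 30 °C
Reagents that add atoms: vinyl acetate, CC(=O)OC=C
Why: lipase-catalysed transesterification with an irreversible acyl donor acetylates only the primary C14 hydroxyl, since the ring-bound secondary C8 hydroxyl next to C7 is too hindered for the active site, under neutral conditions that spare the oxirane and the α-methylene lactone.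

Step 20
Reactants: 26 (1R,6R,7R,8S,10R)-14-acetoxy-1,10-epoxy-8-hydroxygermacra-4,11(13)-dien-12,6-olide
Product: 27 (1R,4E,6R,7R,8S,10R)-14-acetoxy-1,10-epoxy-8-(methacryloyloxy)germacra-4,11(13)-dien-12,6-olide (CNP0150481.4)
Conditions: methacrylic anhydride, Et3N, DMAP (cat.), CH2Cl2, 0 °C to rt
Reagents that add atoms: methacrylic anhydride, CC(=C)C(=O)OC(=O)C(C)=C
Why: DMAP-catalysed acyl transfer esterifies the remaining secondary C8 hydroxyl with retention, and no free hydroxyl is left next to the oxirane.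

**Compound list**

1 | but-3-enylmagnesium bromide | C=CCC[Mg]Br | starting material
2 | ethyl but-2-ynoate | CC#CC(=O)OCC | starting material
3 | but-3-enylcopper (MgBr2 complex, formed in situ) | C=CCC[Cu].Br[Mg]Br | intermediate
4 | ethyl (2E)-3-methylhepta-2,6-dienoate | CCOC(=O)/C=C(\C)CCC=C | intermediate
5 | (2E)-3-methylhepta-2,6-dien-1-ol | OC/C=C(\C)CCC=C | intermediate
6 | (2E)-3-methylhepta-2,6-dienal | O=C/C=C(\C)CCC=C | intermediate
7 | tert-butyldimethyl(prop-2-yn-1-yloxy)silane | C#CCO[Si](C)(C)C(C)(C)C | starting material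
8 | methyl{3-[tert-butyl(dimethyl)silyl]oxyprop-1-yn-1-yl}zinc (formed in situ) | C[Zn]C#CCO[Si](C)(C)C(C)(C)C | intermediate
9 | (4R,5E)-1-{[tert-butyl(dimethyl)silyl]oxy}-6-methyldeca-5,9-dien-2-yn-4-ol | C=CCC/C(C)=C/[C@@H](O)C#CCO[Si](C)(C)C(C)(C)C | intermediate
10 | sodium cyclic alkenylalanate of 9 (five-membered O–Al–C=C ring, Al on the carbon bearing CH2OSi; formed in situ) | C=CCC/C(C)=C/[C@H]1O[Al-](OCCOC)(OCCOC)C(CO[Si](C)(C)C(C)(C)C)=C1.[Na+] | intermediate
11 | (2Z,4R,5E)-1-{[tert-butyl(dimethyl)silyl]oxy}-2-iodo-6-methyldeca-2,5,9-trien-4-ol | C=CCC/C(C)=C/[C@@H](O)/C=C(\I)CO[Si](C)(C)C(C)(C)C | intermediate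
12 | (5R)-3-({[tert-butyl(dimethyl)silyl]oxy}methyl)-5-[(1E)-2-methylhexa-1,5-dien-1-yl]furan-2(5H)-one | C=CCC/C(C)=C/[C@H]1OC(=O)C(CO[Si](C)(C)C(C)(C)C)=C1 | intermediate
13 | (5R)-3-(hydroxymethyl)-5-[(1E)-2-methylhexa-1,5-dien-1-yl]furan-2(5H)-one | C=CCC/C(C)=C/[C@H]1OC(=O)C(CO)=C1 | intermediate
14 | (5R)-3-(bromomethyl)-5-[(1E)-2-methylhexa-1,5-dien-1-yl]furan-2(5H)-one | C=CCC/C(C)=C/[C@H]1OC(=O)C(CBr)=C1 | intermediate
15 | 2-methylidenepropane-1,3-diol | C=C(CO)CO | starting material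
16 | 2-{[(4-methoxybenzyl)oxy]methyl}prop-2-en-1-ol | C=C(CO)COCc1ccc(OC)cc1 | intermediate
17 | 1-({[2-(bromomethyl)prop-2-en-1-yl]oxy}methyl)-4-methoxybenzene | C=C(CBr)COCc1ccc(OC)cc1 | intermediate
18 | 3-{[(4-methoxybenzyl)oxy]methyl}but-3-en-1-ol | C=C(CCO)COCc1ccc(OC)cc1 | intermediate
19 | 3-{[(4-methoxybenzyl)oxy]methyl}but-3-enal | C=C(CC=O)COCc1ccc(OC)cc1 | intermediate
20 | (4R,5R)-4-[(1S)-1-hydroxy-3-{[(4-methoxybenzyl)oxy]methyl}but-3-en-1-yl]-3-methylidene-5-[(1E)-2-methylhexa-1,5-dien-1-yl]oxolan-2-one | C=CCC/C(C)=C/[C@H]1OC(=O)C(=C)[C@@H]1[C@@H](O)CC(=C)COCc1ccc(OC)cc1 | intermediate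
21 | (4S,5R)-4-[(1S)-3-{[(4-methoxybenzyl)oxy]methyl}-1-[(triethylsilyl)oxy]but-3-en-1-yl]-3-methylidene-5-[(1E)-2-methylhexa-1,5-dien-1-yl]oxolan-2-one | C=CCC/C(C)=C/[C@H]1OC(=O)C(=C)[C@@H]1[C@@H](O[Si](CC)(CC)CC)CC(=C)COCc1ccc(OC)cc1 | intermediate
22 | (6R,7S,8S)-14-[(4-methoxybenzyl)oxy]-8-[(triethylsilyl)oxy]germacra-1(10),4,11(13)-trien-12,6-olide (4E; C2 and C9 cis across C1=C10) | CC[Si](CC)(CC)O[C@H]1C/C(COCc3ccc(OC)cc3)=C\CC/C(C)=C/[C@H]2OC(=O)C(=C)[C@H]12 | intermediate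
23 | (6R,7S,8S)-14-hydroxy-8-[(triethylsilyl)oxy]germacra-1(10),4,11(13)-trien-12,6-olide | CC[Si](CC)(CC)O[C@H]1C/C(CO)=C\CC/C(C)=C/[C@H]2OC(=O)C(=C)[C@H]12 | intermediate
24 | (1R,6R,7S,8S,10R)-1,10-epoxy-14-hydroxy-8-[(triethylsilyl)oxy]germacra-4,11(13)-dien-12,6-olide | CC[Si](CC)(CC)O[C@H]1C[C@]2(CO)O[C@@H]2CC/C(C)=C/[C@H]2OC(=O)C(=C)[C@H]12 | intermediate
25 | (1R,6R,7R,8S,10R)-1,10-epoxy-8,14-dihydroxygermacra-4,11(13)-dien-12,6-olide | O[C@H]1C[C@]2(CO)O[C@@H]2CC/C(C)=C/[C@H]2OC(=O)C(=C)[C@H]12 | intermediate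
26 | (1R,6R,7R,8S,10R)-14-acetoxy-1,10-epoxy-8-hydroxygermacra-4,11(13)-dien-12,6-olide | O[C@H]1C[C@]2(COC(C)=O)O[C@@H]2CC/C(C)=C/[C@H]2OC(=O)C(=C)[C@H]12 | intermediate
27 | (1R,4E,6R,7R,8S,10R)-14-acetoxy-1,10-epoxy-8-(methacryloyloxy)germacra-4,11(13)-dien-12,6-olide (CNP0150481.4) | C=C(C)C(=O)O[C@H]1C[C@]2(COC(C)=O)O[C@@H]2CC/C(C)=C/[C@H]2OC(=O)C(=C)[C@H]12 | target

**Step count and risks**

Total step count: 20. Longest linear sequence: 16 steps (steps 1–8, then 13–20); the aldehyde branch (steps 9–12) is four steps.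

Most likely to fail, in this order:

1. Step 15. Closing a ten-membered ring to a trisubstituted alkene by metathesis can stall or give oligomers. The fallback closes the ring by a CrCl2/NiCl2 (Nozaki–Hiyama–Kishi) reaction between C1 and C10 and then moves the oxygen from C1 to C14; it sets out from 2 and comes back at 23. Commercial [2-(1,3-dioxolan-2-yl)ethyl]magnesium bromide F1 is turned with CuBr·SMe2 into [2-(1,3-dioxolan-2-yl)ethyl]copper F2 and added to 2 to give ethyl (2E)-5-(1,3-dioxolan-2-yl)-3-methylpent-2-enoate F3. The operations of steps 2 to 8 then follow: iBu2AlH gives (2E)-5-(1,3-dioxolan-2-yl)-3-methylpent-2-en-1-ol F4, MnO2 the enal F5, the ProPhenol alkynylation with 7 the (4R)-propargylic alcohol F6, hydroalumination the cyclic alkenylalanate F7, iodination the Z-vinyl iodide F8, carbonylative lactonization the silyloxymethyl butenolide F9, HF·pyridine the hydroxymethyl butenolide F10 and CBr4/PPh3 the bromomethyl butenolide F11. Commercial 3-bromobut-3-en-1-ol F12 is oxidised with Dess–Martin periodinane to 3-bromobut-3-enal F13, and Zn Barbier coupling of F11 with F13 gives the homoallylic alcohol F14. 1 M aq. HCl in THF frees the hydroxy aldehyde F15, and Et3SiCl/imidazole gives the silyl ether aldehyde F16. CrCl2 with NiCl2 (cat.) in DMSO/THF at 2 mM joins the vinyl bromide carbon to the aldehyde and gives the macrocyclic 1-hydroxy-10(14)-methylidene compound F17 (both C1 epimers serve). A 1,3-transposition of this allylic alcohol catalysed by Ph3SiOReO3 in Et2O at −50 to 0 °C (formal [3,3] shift with C2 equatorial in the chair) moves the hydroxyl to C14 and the double bond to C1=C10 with C2 and C9 cis, which is 23.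

2. Step 17. The macrocycle may present the required alkene face poorly, or the ring bias may oppose the tartrate. The fallback replaces reagent control by delivery from the neighbouring stereocentre; it sets out from 23 and comes back at 26. HF·pyridine removes the silyl group to give the diol (6R,7R,8S)-8,14-dihydroxygermacra-1(10),4,11(13)-trien-12,6-olide F18. The lipase with vinyl acetate acetylates its primary hydroxyl to the monoacetate (6R,7R,8S)-14-acetoxy-8-hydroxygermacra-1(10),4,11(13)-trien-12,6-olide F19. VO(acac)2 (cat.) with t-BuOOH in CH2Cl2 at 0 °C, directed by the homoallylic C8 hydroxyl, then epoxidises C1=C10 only and gives 26; the facial outcome has to be confirmed by NOE.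

3. Step 13. The C8 configuration rests on the chair transition state, and the C8 epimer may dominate. The fallback inverts C8 while putting on the final ester; it sets out from 14 and 19 and comes back at 27. Their coupling then gives the C8 epimer (4R,5R)-4-[(1R)-1-hydroxy-3-{[(4-methoxybenzyl)oxy]methyl}but-3-en-1-yl]-3-methylidene-5-[(1E)-2-methylhexa-1,5-dien-1-yl]oxolan-2-one F20. A Mitsunobu reaction with methacrylic acid (PPh3, DIAD, toluene, 0 °C) inverts C8 and gives the (8S)-methacrylate seco-diene F21. Ring-closing metathesis as in step 15 gives the macrocyclic 14-(4-methoxybenzyl) ether 8-methacrylate F22, DDQ the 14-hydroxy 8-methacrylate F23, and the epoxidation of step 17 the epoxy alcohol F24. The lipase with vinyl acetate then acetylates C14 to give 27.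

**Further compounds**

F1 | step 15 | [2-(1,3-dioxolan-2-yl)ethyl]magnesium bromide | Br[Mg]CCC1OCCO1
F2 | step 15 | [2-(1,3-dioxolan-2-yl)ethyl]copper (MgBr2 complex, formed in situ) | [Cu]CCC1OCCO1.Br[Mg]Br
F3 | step 15 | ethyl (2E)-5-(1,3-dioxolan-2-yl)-3-methylpent-2-enoate | CCOC(=O)/C=C(\C)CCC1OCCO1
F4 | step 15 | (2E)-5-(1,3-dioxolan-2-yl)-3-methylpent-2-en-1-ol | OC/C=C(\C)CCC1OCCO1
F5 | step 15 | (2E)-5-(1,3-dioxolan-2-yl)-3-methylpent-2-enal | O=C/C=C(\C)CCC1OCCO1
F6 | step 15 | (4R,5E)-1-{[tert-butyl(dimethyl)silyl]oxy}-8-(1,3-dioxolan-2-yl)-6-methyloct-5-en-2-yn-4-ol | O1CCOC1CC/C(C)=C/[C@@H](O)C#CCO[Si](C)(C)C(C)(C)C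
F7 | step 15 | sodium cyclic alkenylalanate of F6 (formed in situ) | O1CCOC1CC/C(C)=C/[C@H]1O[Al-](OCCOC)(OCCOC)C(CO[Si](C)(C)C(C)(C)C)=C1.[Na+]
F8 | step 15 | (2Z,4R,5E)-1-{[tert-butyl(dimethyl)silyl]oxy}-8-(1,3-dioxolan-2-yl)-2-iodo-6-methylocta-2,5-dien-4-ol | O1CCOC1CC/C(C)=C/[C@@H](O)/C=C(\I)CO[Si](C)(C)C(C)(C)C
F9 | step 15 | (5R)-3-({[tert-butyl(dimethyl)silyl]oxy}methyl)-5-[(1E)-4-(1,3-dioxolan-2-yl)-2-methylbut-1-en-1-yl]furan-2(5H)-one | O1CCOC1CC/C(C)=C/[C@H]1OC(=O)C(CO[Si](C)(C)C(C)(C)C)=C1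
F10 | step 15 | (5R)-5-[(1E)-4-(1,3-dioxolan-2-yl)-2-methylbut-1-en-1-yl]-3-(hydroxymethyl)furan-2(5H)-one | O1CCOC1CC/C(C)=C/[C@H]1OC(=O)C(CO)=C1
F11 | step 15 | (5R)-3-(bromomethyl)-5-[(1E)-4-(1,3-dioxolan-2-yl)-2-methylbut-1-en-1-yl]furan-2(5H)-one | O1CCOC1CC/C(C)=C/[C@H]1OC(=O)C(CBr)=C1
F12 | step 15 | 3-bromobut-3-en-1-ol | C=C(Br)CCO
F13 | step 15 | 3-bromobut-3-enal | C=C(Br)CC=O
F14 | step 15 | (4R,5R)-4-[(1S)-3-bromo-1-hydroxybut-3-en-1-yl]-5-[(1E)-4-(1,3-dioxolan-2-yl)-2-methylbut-1-en-1-yl]-3-methylideneoxolan-2-one | O1CCOC1CC/C(C)=C/[C@H]1OC(=O)C(=C)[C@@H]1[C@@H](O)CC(Br)=C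
F15 | step 15 | (4E)-5-{(2R,3R)-3-[(1S)-3-bromo-1-hydroxybut-3-en-1-yl]-4-methylidene-5-oxooxolan-2-yl}-4-methylpent-4-enal | O=CCC/C(C)=C/[C@H]1OC(=O)C(=C)[C@@H]1[C@@H](O)CC(Br)=C
F16 | step 15 | (4E)-5-{(2R,3S)-3-[(1S)-3-bromo-1-[(triethylsilyl)oxy]but-3-en-1-yl]-4-methylidene-5-oxooxolan-2-yl}-4-methylpent-4-enal | O=CCC/C(C)=C/[C@H]1OC(=O)C(=C)[C@@H]1[C@@H](O[Si](CC)(CC)CC)CC(Br)=C
F17 | step 15 | (6R,7S,8S)-1-hydroxy-8-[(triethylsilyl)oxy]germacra-4,10(14),11(13)-trien-12,6-olide (C1 epimers) | CC[Si](CC)(CC)O[C@H]1CC(=C)C(O)CC/C(C)=C/[C@H]2OC(=O)C(=C)[C@H]12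
F18 | step 17 | (6R,7R,8S)-8,14-dihydroxygermacra-1(10),4,11(13)-trien-12,6-olide | O[C@H]1C/C(CO)=C\CC/C(C)=C/[C@H]2OC(=O)C(=C)[C@H]12
F19 | step 17 | (6R,7R,8S)-14-acetoxy-8-hydroxygermacra-1(10),4,11(13)-trien-12,6-olide | O[C@H]1C/C(COC(C)=O)=C\CC/C(C)=C/[C@H]2OC(=O)C(=C)[C@H]12
F20 | step 13 | (4R,5R)-4-[(1R)-1-hydroxy-3-{[(4-methoxybenzyl)oxy]methyl}but-3-en-1-yl]-3-methylidene-5-[(1E)-2-methylhexa-1,5-dien-1-yl]oxolan-2-one | C=CCC/C(C)=C/[C@H]1OC(=O)C(=C)[C@@H]1[C@H](O)CC(=C)COCc1ccc(OC)cc1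
F21 | step 13 | (1S)-3-{[(4-methoxybenzyl)oxy]methyl}-1-{(2R,3R)-4-methylidene-2-[(1E)-2-methylhexa-1,5-dien-1-yl]-5-oxooxolan-3-yl}but-3-en-1-yl 2-methylprop-2-enoate | C=CCC/C(C)=C/[C@H]1OC(=O)C(=C)[C@@H]1[C@@H](OC(=O)C(C)=C)CC(=C)COCc1ccc(OC)cc1
F22 | step 13 | (6R,7R,8S)-14-[(4-methoxybenzyl)oxy]-8-(methacryloyloxy)germacra-1(10),4,11(13)-trien-12,6-olide | C=C(C)C(=O)O[C@H]1C/C(COCc3ccc(OC)cc3)=C\CC/C(C)=C/[C@H]2OC(=O)C(=C)[C@H]12
F23 | step 13 | (6R,7R,8S)-14-hydroxy-8-(methacryloyloxy)germacra-1(10),4,11(13)-trien-12,6-olide | C=C(C)C(=O)O[C@H]1C/C(CO)=C\CC/C(C)=C/[C@H]2OC(=O)C(=C)[C@H]12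
F24 | step 13 | (1R,6R,7R,8S,10R)-1,10-epoxy-14-hydroxy-8-(methacryloyloxy)germacra-4,11(13)-dien-12,6-olide | C=C(C)C(=O)O[C@H]1C[C@]2(CO)O[C@@H]2CC/C(C)=C/[C@H]2OC(=O)C(=C)[C@H]12
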